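The numbers in the tables are calculated for an exercise; scatter was added.

Slowness is what the teal run shows first: with the incoming ligand near one equivalent, 77.2 % of the starting complex still stands at 20.0 min. Let M be the fraction of starting complex remaining. If every step is first order in ligand, M can serve as a clock in place of time, and one pair of readings agrees with this. Teal reads 1.4 % of complex with two exchanged at M = 77.2 %, and amber, with 6.32 times the ligand, reads 1.1 % at M = 75.7 %, a gap smaller than the scatter.

| setting | teal | amber | south-west | north-west | north-east |
|---|---|---|---|---|---|
| starting complex | 0.020 M | 0.020 M | 0.020 M | 0.020 M | 0.020 M |
| incoming ligand | 0.019 M | 0.12 M | 0.0800 M | 0.0400 M | 0.0160 M |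
| capture agent | 0.40 mM | 0.40 mM | 0.400 mM | 0.400 mM | 0.400 mM |
| remark | run made earlier | run made earlier |  |  |  |
| time |  |  | 40 min | 40 min | 40 min |

- teal (time / min: complex with two exchanged / %, starting complex / %): 4.00: 1.3, 94.1; 8.00: 0.3, 89.7; 12.0: 0.1, 84.5; 15.0: 0.5, 81.9; 20.0: 1.4, 77.2
- amber (time / min: complex with two exchanged / %, starting complex / %): 1.50: 1.3, 87.1; 3.00: 1.1, 75.7; 6.00: 4.2, 58.5; 10.0: 5.8, 42.2; 20.0: 8.3, 19.5

(each reading ± 0.5 percentage points)



- which of these holds the largest part of the starting complex at the end of south-west (starting complex / complex with one exchanged / complex with two exchanged)
- which of these holds the largest part of the starting complex at the end of north-west (starting complex / complex with one exchanged / complex with two exchanged)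
- which of these holds the largest part of the starting complex at the end of north-east (starting complex / complex with one exchanged / complex with two exchanged)
- final complex with two exchanged in south-west, as a percentage of the starting complex charged

The zero of the scale is two equal, independent sites, which give (1 − √M)² of complex with two exchanged. At amber's last M that is 31.2 %, yet the reading is lower, 8.3 %, so in amber this complex is made more slowly than two equal sites give, or is used up as well, or both. Its selectivity S, the complex with two exchanged per starting complex converted, reads 10.1 % at 6.00 min and 10.3 % at 20.0 min.

Taking S as steady, with n the final complex with two exchanged as a share of the charge, n = S(1 − M), and ligand and time enter through M. From amber's first reading, k = 0.767 /M/min, which with ligand held at its charge gives M = 8.58 % for south-west. Scaling amber's last M by ligand charge times time gives 11.3 %. That gap moves n by 0.28 percentage points, less than the scatter. The capture agent, at 2.00 % of the starting complex, was the same in both runs, so they do not show its effect. At a given M, n moves in proportion to S, and S rests on one reading with a scatter of 0.5 points. This reckoning gives 9.14 %.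

The forecast says complex with one exchanged, complex with one exchanged and starting complex for south-west, north-west and north-east, and 6 % for n, higher ligand being tied to a higher ratio: “The ratio therefore appears to scale roughly with ligand”. The reckoning above ties the ratio to M instead, and its number comes out higher than the forecast's.

South-west gives 8.19 %, and the three choices stand as forecast: complex with one exchanged, complex with one exchanged, starting complex. At 40.0 min in south-west, complex with two exchanged is made 0.961 times as fast as it is used up, each step taken net. With the M found in south-west, 14.5 %, S gives 8.81 %.

    complex with two exchanged ⇌ isomer of the product (K = 0.620, k = 0.0180 /min)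
    starting complex + incoming ligand → leaving ligand + complex with one exchanged (k = 0.790 /M/min)
    complex with one exchanged + capture agent → trapped intermediate (k = 1.30 /M/min)
    complex with two exchanged + incoming ligand → over-reaction product (k = 2.40 /M/min)
    complex with one exchanged + incoming ligand → leaving ligand + complex with two exchanged (k = 0.500 /M/min)

A neighbour of south-west charged with 0.080 M of starting complex ends at M = 37.8 %, so S gives 6.41 %; the computed value is 6.20 %.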